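The α-methylene-γ-butyrolactone (O1, C12, C11, C13, fused at C6–C7) is left out until late and is then annulated in one operation onto a lactone-free ten-membered carbocycle. A palladium-catalysed (3+2) heteroannulation of 2-bromoacrylic acid with the ring diene C4=C5–C6=C7 forms C7–C11 by carbopalladation and closes the lactone when the carboxylate oxygen attacks C6 of the resulting C4–C5–C6 π-allyl. It exploits the fact that O1 sits on C6, allylic to the C4=C5 alkene. The precursor is a (Z,Z)-diene cyclodecatriene made by ring-closing metathesis; its C8 ether, carried in the epimeric configuration, steers the annulation and is inverted later by Mitsunobu esterification.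

Key step: step 11

Remark on numbering: atom labels follow germacrane numbering. C1–C10 are the ring carbons, C11/C12/C13 the lactone α-carbon, carbonyl carbon and exocyclic methylene, C14 the ester carbon on C10, C15 the hydroxymethyl carbon on C4, and O1 the lactone ring oxygen.

Assumption: the ring-closing metathesis of step 10 should give the (Z)-C6=C7 alkene, as is usual for a ten-membered ring; the facial argument of step 11 is made for this isomer.

Step 1
Reactants: 1 triethyl phosphonoacetate; 2 4-bromobut-1-yne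
Product: 3 ethyl 2-(diethoxyphosphoryl)hex-5-ynoate (racemic)
Conditions: NaH, DMF, 0 °C then 50 °C
Reagents that add atoms: none
Why: SN2 C-alkylation of the phosphonoacetate anion attaches the C3–C2–C1≡C10 chain; the stereocentre formed is destroyed in step 2.

Step 2
Reactants: 3 ethyl 2-(diethoxyphosphoryl)hex-5-ynoate; 4 acrolein
Product: 5 ethyl (2E)-2-(but-3-yn-1-yl)penta-2,4-dienoate
Conditions: NaH, THF, 0 °C; then 4, −78 → 0 °C
Reagents that add atoms: none
Why: Horner–Wadsworth–Emmons olefination of the stabilised phosphonate should favour the 2E dienoate, with the vinyl group (C6) trans to the ester carbon (C15) and cis to C3, which is the C4=C5 geometry of the target.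

Step 3
Reactants: 5 ethyl (2E)-2-(but-3-yn-1-yl)penta-2,4-dienoate
Product: 6 (2E)-2-(but-3-yn-1-yl)penta-2,4-dien-1-ol
Conditions: i-Bu2AlH (2.5 equiv), CH2Cl2, −78 °C; aqueous potassium sodium tartrate
Reagents that add atoms: none
Why: 1,2-reduction of the conjugated ester by the aluminium hydride gives the C15 allylic alcohol and leaves diene and alkyne untouched.

Step 4
Reactants: 6 (2E)-2-(but-3-yn-1-yl)penta-2,4-dien-1-ol
Product: 7 tert-butyl{[(2E)-2-(but-3-yn-1-yl)penta-2,4-dien-1-yl]oxy}diphenylsilane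
Conditions: TBDPSCl, imidazole, CH2Cl2, rt
Reagents that add atoms: tert-butyl(chloro)diphenylsilane, CC(C)(C)[Si](Cl)(c1ccccc1)c1ccccc1
Why: silylation of the primary alcohol gives an ether that should survive the organometallic, palladium, DDQ and Mitsunobu steps and is removed last.

Step 5
Reactants: 8 2-vinyloxirane (racemic); 9 (4-methoxyphenyl)methanol
Product: 10 (2R)-2-[(4-methoxybenzyl)oxy]but-3-en-1-ol
Conditions: Pd2(dba)3·CHCl3 (1 mol %), N,N'-bis[2-(diphenylphosphino)benzoyl]cyclohexane-1,2-diamine (3 mol %, the trans enantiomer that gives the 2R ether), Et3B (1 mol %), CH2Cl2, rt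
Reagents that add atoms: none
Why: palladium-catalysed dynamic kinetic asymmetric allylic etherification, in which both epoxide enantiomers converge on one π-allyl complex and the borate delivers the alkoxide to the internal carbon; the chiral ligand sets C8.

Step 6
Reactants: 10 (2R)-2-[(4-methoxybenzyl)oxy]but-3-en-1-ol
Product: 11 (2R)-2-[(4-methoxybenzyl)oxy]but-3-enal
Conditions: Dess–Martin periodinane, NaHCO3, CH2Cl2, 0 °C; used crude at once
Reagents that add atoms: none
Why: buffered Dess–Martin oxidation at low temperature should give the labile α-alkoxy-β,γ-unsaturated aldehyde without epimerisation or double-bond migration if it is used immediately.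

Step 7
Reactants: 7 tert-butyl{[(2E)-2-(but-3-yn-1-yl)penta-2,4-dien-1-yl]oxy}diphenylsilane; 11 (2R)-2-[(4-methoxybenzyl)oxy]but-3-enal
Product: 13 (3R,4R,9E)-9-{[tert-butyl(diphenyl)silyl]oxymethyl}-3-[(4-methoxybenzyl)oxy]dodeca-1,9,11-trien-5-yn-4-ol, via alkynylzinc bromide 12 (not isolated)
Conditions: n-BuLi, Et2O, −78 °C; ZnBr2, −78 → 0 °C; then 11, −78 → −20 °C
Reagents that add atoms: zinc bromide, [Zn+2].[Br-].[Br-] (its zinc and one bromide stay only in 12)
Why: chelation-controlled (Cram-chelate) addition of the alkynylzinc to the α-alkoxy aldehyde forms C9–C10 and should set C9 syn to the C8 ether, the nucleophile entering past the small α-hydrogen of the zinc chelate.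

Step 8
Reactants: 13 (3R,4R,9E)-9-{[tert-butyl(diphenyl)silyl]oxymethyl}-3-[(4-methoxybenzyl)oxy]dodeca-1,9,11-trien-5-yn-4-ol
Product: 15 (3R,4S,5E,9E)-9-{[tert-butyl(diphenyl)silyl]oxymethyl}-5-iodo-3-[(4-methoxybenzyl)oxy]dodeca-1,5,9,11-tetraen-4-ol, via vinylstannane 14 (not isolated)
Conditions: Pd(PPh3)2Cl2 (2 mol %), Bu3SnH (1.1 equiv), THF, 0 °C; then N-iodosuccinimide, 0 °C
Reagents that add atoms: tributyltin hydride, CCCC[SnH](CCCC)CCCC (its tin stays only in 14); N-iodosuccinimide, O=C1CCC(=O)N1I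
Why: palladium-catalysed syn-hydrostannation, in which the free propargylic hydroxyl steers tin to the proximal carbon C10, followed by iododestannylation with retention; this fixes C2 cis to C9 on the future C1=C10 alkene.

Step 9
Reactants: 15 (3R,4S,5E,9E)-9-{[tert-butyl(diphenyl)silyl]oxymethyl}-5-iodo-3-[(4-methoxybenzyl)oxy]dodeca-1,5,9,11-tetraen-4-ol
Product: 16 methyl (2E,6E)-6-{[tert-butyl(diphenyl)silyl]oxymethyl}-2-{(1R,2R)-1-hydroxy-2-[(4-methoxybenzyl)oxy]but-3-en-1-yl}nona-2,6,8-trienoate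
Conditions: Pd(PPh3)2Cl2 (5 mol %), CO (1 atm), Et3N, MeOH–DMF (1:1), 50 °C
Reagents that add atoms: carbon monoxide, [C-]#[O+]; methanol, CO
Why: palladium-catalysed methoxycarbonylation of the vinyl iodide proceeds with retention of alkene geometry and installs the C14 ester trans to C2; methanol in large excess should outcompete the neighbouring hydroxyl for the acylpalladium.

Step 10
Reactants: 16 methyl (2E,6E)-6-{[tert-butyl(diphenyl)silyl]oxymethyl}-2-{(1R,2R)-1-hydroxy-2-[(4-methoxybenzyl)oxy]but-3-en-1-yl}nona-2,6,8-trienoate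
Product: 17 methyl (1E,5E,7Z,9R,10R)-5-{[tert-butyl(diphenyl)silyl]oxymethyl}-10-hydroxy-9-[(4-methoxybenzyl)oxy]cyclodeca-1,5,7-triene-1-carboxylate
Conditions: second-generation Grubbs catalyst RuCl2(=CHPh)(H2IMes)(PCy3) (10 mol %), 1,4-benzoquinone (20 mol %), CH2Cl2 (1 mM), 40 °C
Reagents that add atoms: none
Why: diene–ene ring-closing metathesis between the C7 vinyl group and the terminal alkene of the diene; the two trisubstituted alkenes are inert, the cis-configured C1=C10 and C4=C5 units fold the chain, and a ten-membered ring should close to the (Z)-C6=C7 alkene.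

Step 11
Reactants: 17 methyl (1E,5E,7Z,9R,10R)-5-{[tert-butyl(diphenyl)silyl]oxymethyl}-10-hydroxy-9-[(4-methoxybenzyl)oxy]cyclodeca-1,5,7-triene-1-carboxylate; 18 2-bromoacrylic acid
Product: 19 methyl (3aS,4R,5R,6E,10E,11aR)-10-{[tert-butyl(diphenyl)silyl]oxymethyl}-5-hydroxy-4-[(4-methoxybenzyl)oxy]-3-methylidene-2-oxo-2,3,3a,4,5,8,9,11a-octahydrocyclodeca[b]furan-6-carboxylate
Conditions: Pd(OAc)2 (10 mol %), PPh3 (20 mol %), n-Bu4NCl (1 equiv), NaHCO3 (3 equiv), 18 (2 equiv), DMF, 80 °C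
Reagents that add atoms: none
Why: Zerovalent palladium inserts into the C–Br bond of 18, the α-carboxyvinylpalladium adds syn across C6=C7 with carbon going to the less substituted diene terminus C7, and the tethered carboxylate oxygen then attacks C6 of the C4–C5–C6 π-allylpalladium, closing the five-membered lactone by a 5-exo allylic substitution (a formal (3+2) annulation). The closest known reaction type is the Larock heteroannulation of 1,3-dienes with halo carboxylic acids (carbopalladation followed by π-allyl capture). C7 is set by attack on the outer face of the ring: A(1,3) strain with C5 keeps H8 in the diene plane, so the vinyl group enters anti to the C8–C9 ring bond and ends trans to the C8 ether. C6 is set by the carboxylate attacking anti to palladium (chloride keeps it off the metal), a net anti addition across the (Z)-alkene that gives the trans-fused lactone, and reversible ionisation of the allylic lactone by zerovalent palladium should correct any cis-fused isomer. The step needs regioselectivity (C7 over the fully substituted C4 in the addition, C6 over the tertiary C4 in the ring closure) and chemoselectivity over the C1=C10 acrylate, and both follow from the substitution pattern and the electron-poor, trisubstituted nature of the acrylate. The C4=C5 geometry is kept because C3 stays on the same side of the allyl unit, held by the ring.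

Step 12
Reactants: 19 methyl (3aS,4R,5R,6E,10E,11aR)-10-{[tert-butyl(diphenyl)silyl]oxymethyl}-5-hydroxy-4-[(4-methoxybenzyl)oxy]-3-methylidene-2-oxo-2,3,3a,4,5,8,9,11a-octahydrocyclodeca[b]furan-6-carboxylate
Product: 20 methyl (3aS,4R,5R,6E,10E,11aR)-5-(acetyloxy)-10-{[tert-butyl(diphenyl)silyl]oxymethyl}-4-[(4-methoxybenzyl)oxy]-3-methylidene-2-oxo-2,3,3a,4,5,8,9,11a-octahydrocyclodeca[b]furan-6-carboxylate
Conditions: Ac2O, pyridine, DMAP (cat.), CH2Cl2, 0 °C → rt
Reagents that add atoms: acetic anhydride, CC(=O)OC(C)=O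
Why: acylation of the only free hydroxyl (C9) with retention; it is done after step 11 because this allylic acetate would be ionised by zerovalent palladium.

Step 13
Reactants: 20 methyl (3aS,4R,5R,6E,10E,11aR)-5-(acetyloxy)-10-{[tert-butyl(diphenyl)silyl]oxymethyl}-4-[(4-methoxybenzyl)oxy]-3-methylidene-2-oxo-2,3,3a,4,5,8,9,11a-octahydrocyclodeca[b]furan-6-carboxylate
Product: 21 methyl (3aR,4R,5R,6E,10E,11aR)-5-(acetyloxy)-10-{[tert-butyl(diphenyl)silyl]oxymethyl}-4-hydroxy-3-methylidene-2-oxo-2,3,3a,4,5,8,9,11a-octahydrocyclodeca[b]furan-6-carboxylate (the 3a descriptor changes by CIP priority only)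
Conditions: DDQ, CH2Cl2–pH 7 buffer (10:1), 0 °C → rt
Reagents that add atoms: none
Why: oxidative cleavage of the 4-methoxybenzyl ether under neutral conditions frees the C8 hydroxyl without acyl migration from C9.

Step 14
Reactants: 21 methyl (3aR,4R,5R,6E,10E,11aR)-5-(acetyloxy)-10-{[tert-butyl(diphenyl)silyl]oxymethyl}-4-hydroxy-3-methylidene-2-oxo-2,3,3a,4,5,8,9,11a-octahydrocyclodeca[b]furan-6-carboxylate; 22 methacrylic acid
Product: 23 methyl (3aS,4S,5R,6E,10E,11aR)-5-(acetyloxy)-10-{[tert-butyl(diphenyl)silyl]oxymethyl}-3-methylidene-4-[(2-methylprop-2-enoyl)oxy]-2-oxo-2,3,3a,4,5,8,9,11a-octahydrocyclodeca[b]furan-6-carboxylate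
Conditions: PPh3, DIAD (premixed, 0 °C), then 21 and 22, toluene, 0 °C → rt
Reagents that add atoms: none
Why: Mitsunobu esterification displaces the activated C8 oxygen by methacrylate in an SN2 process with inversion, which turns the 8R carbinol that steered step 11 into the 8S ester of the target.

Step 15
Reactants: 23 methyl (3aS,4S,5R,6E,10E,11aR)-5-(acetyloxy)-10-{[tert-butyl(diphenyl)silyl]oxymethyl}-3-methylidene-4-[(2-methylprop-2-enoyl)oxy]-2-oxo-2,3,3a,4,5,8,9,11a-octahydrocyclodeca[b]furan-6-carboxylate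
Product: 24 methyl (3aS,4S,5R,6E,10E,11aR)-5-(acetyloxy)-10-(hydroxymethyl)-3-methylidene-4-[(2-methylprop-2-enoyl)oxy]-2-oxo-2,3,3a,4,5,8,9,11a-octahydrocyclodeca[b]furan-6-carboxylate
Conditions: HF·pyridine, pyridine, THF, 0 °C → rt
Reagents that add atoms: none
Why: buffered fluoride cleavage of the silyl ether frees the C15 hydroxyl without touching the acetate, the methacrylate or the α-methylene lactone.

Compound list

1 | triethyl phosphonoacetate | CCOC(=O)CP(=O)(OCC)OCC | starting material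
2 | 4-bromobut-1-yne | BrCCC#C | starting material
3 | ethyl 2-(diethoxyphosphoryl)hex-5-ynoate (racemic) | CCOC(=O)C(CCC#C)P(=O)(OCC)OCC | intermediate
4 | acrolein (prop-2-enal) | C=CC=O | starting material
5 | ethyl (2E)-2-(but-3-yn-1-yl)penta-2,4-dienoate | CCOC(=O)/C(CCC#C)=C/C=C | intermediate
6 | (2E)-2-(but-3-yn-1-yl)penta-2,4-dien-1-ol | OC/C(CCC#C)=C/C=C | intermediate
7 | tert-butyl{[(2E)-2-(but-3-yn-1-yl)penta-2,4-dien-1-yl]oxy}diphenylsilane | CC(C)(C)[Si](OC/C(CCC#C)=C/C=C)(c1ccccc1)c1ccccc1 | intermediate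
8 | 2-vinyloxirane (racemic) | C=CC1CO1 | starting material
9 | (4-methoxyphenyl)methanol | COc1ccc(CO)cc1 | starting material
10 | (2R)-2-[(4-methoxybenzyl)oxy]but-3-en-1-ol | C=C[C@H](CO)OCc1ccc(OC)cc1 | intermediate
11 | (2R)-2-[(4-methoxybenzyl)oxy]but-3-enal | C=C[C@H](C=O)OCc1ccc(OC)cc1 | intermediate
12 | bromo[(5E)-5-{[tert-butyl(diphenyl)silyl]oxymethyl}octa-5,7-dien-1-yn-1-yl]zinc (alkynylzinc bromide) | Br[Zn]C#CCC/C(CO[Si](c1ccccc1)(c1ccccc1)C(C)(C)C)=C\C=C | intermediate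
13 | (3R,4R,9E)-9-{[tert-butyl(diphenyl)silyl]oxymethyl}-3-[(4-methoxybenzyl)oxy]dodeca-1,9,11-trien-5-yn-4-ol | C=C[C@@H](OCc1ccc(OC)cc1)[C@H](O)C#CCC/C(CO[Si](c1ccccc1)(c1ccccc1)C(C)(C)C)=C\C=C | intermediate
14 | (3R,4S,5E,9E)-9-{[tert-butyl(diphenyl)silyl]oxymethyl}-3-[(4-methoxybenzyl)oxy]-5-(tributylstannyl)dodeca-1,5,9,11-tetraen-4-ol (vinylstannane) | C=C[C@@H](OCc1ccc(OC)cc1)[C@H](O)/C(=C\CC/C(CO[Si](c1ccccc1)(c1ccccc1)C(C)(C)C)=C\C=C)[Sn](CCCC)(CCCC)CCCC | intermediate
15 | (3R,4S,5E,9E)-9-{[tert-butyl(diphenyl)silyl]oxymethyl}-5-iodo-3-[(4-methoxybenzyl)oxy]dodeca-1,5,9,11-tetraen-4-ol | C=C[C@@H](OCc1ccc(OC)cc1)[C@H](O)/C(I)=C\CC/C(CO[Si](c1ccccc1)(c1ccccc1)C(C)(C)C)=C\C=C | intermediate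
16 | methyl (2E,6E)-6-{[tert-butyl(diphenyl)silyl]oxymethyl}-2-{(1R,2R)-1-hydroxy-2-[(4-methoxybenzyl)oxy]but-3-en-1-yl}nona-2,6,8-trienoate | C=C[C@@H](OCc1ccc(OC)cc1)[C@H](O)/C(C(=O)OC)=C\CC/C(CO[Si](c1ccccc1)(c1ccccc1)C(C)(C)C)=C\C=C | intermediate
17 | methyl (1E,5E,7Z,9R,10R)-5-{[tert-butyl(diphenyl)silyl]oxymethyl}-10-hydroxy-9-[(4-methoxybenzyl)oxy]cyclodeca-1,5,7-triene-1-carboxylate | COC(=O)/C1=C/CC/C(CO[Si](c2ccccc2)(c2ccccc2)C(C)(C)C)=C\C=C/[C@@H](OCc2ccc(OC)cc2)[C@@H]1O | intermediate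
18 | 2-bromoacrylic acid (2-bromoprop-2-enoic acid) | C=C(Br)C(=O)O | starting material
19 | methyl (3aS,4R,5R,6E,10E,11aR)-10-{[tert-butyl(diphenyl)silyl]oxymethyl}-5-hydroxy-4-[(4-methoxybenzyl)oxy]-3-methylidene-2-oxo-2,3,3a,4,5,8,9,11a-octahydrocyclodeca[b]furan-6-carboxylate | COc1ccc(CO[C@@H]2[C@H]3C(=C)C(=O)O[C@@H]3/C=C(/CO[Si](c4ccccc4)(c4ccccc4)C(C)(C)C)CC/C=C(/C(=O)OC)[C@H]2O)cc1 | intermediate
20 | methyl (3aS,4R,5R,6E,10E,11aR)-5-(acetyloxy)-10-{[tert-butyl(diphenyl)silyl]oxymethyl}-4-[(4-methoxybenzyl)oxy]-3-methylidene-2-oxo-2,3,3a,4,5,8,9,11a-octahydrocyclodeca[b]furan-6-carboxylate | COc1ccc(CO[C@@H]2[C@H]3C(=C)C(=O)O[C@@H]3/C=C(/CO[Si](c4ccccc4)(c4ccccc4)C(C)(C)C)CC/C=C(/C(=O)OC)[C@H]2OC(C)=O)cc1 | intermediate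
21 | methyl (3aR,4R,5R,6E,10E,11aR)-5-(acetyloxy)-10-{[tert-butyl(diphenyl)silyl]oxymethyl}-4-hydroxy-3-methylidene-2-oxo-2,3,3a,4,5,8,9,11a-octahydrocyclodeca[b]furan-6-carboxylate | O[C@@H]1[C@H]2C(=C)C(=O)O[C@@H]2/C=C(/CO[Si](c3ccccc3)(c3ccccc3)C(C)(C)C)CC/C=C(/C(=O)OC)[C@H]1OC(C)=O | intermediate
22 | methacrylic acid (2-methylprop-2-enoic acid) | C=C(C)C(=O)O | starting material
23 | methyl (3aS,4S,5R,6E,10E,11aR)-5-(acetyloxy)-10-{[tert-butyl(diphenyl)silyl]oxymethyl}-3-methylidene-4-[(2-methylprop-2-enoyl)oxy]-2-oxo-2,3,3a,4,5,8,9,11a-octahydrocyclodeca[b]furan-6-carboxylate | C=C(C)C(=O)O[C@H]1[C@H]2C(=C)C(=O)O[C@@H]2/C=C(/CO[Si](c3ccccc3)(c3ccccc3)C(C)(C)C)CC/C=C(/C(=O)OC)[C@H]1OC(C)=O | intermediate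
24 | methyl (3aS,4S,5R,6E,10E,11aR)-5-(acetyloxy)-10-(hydroxymethyl)-3-methylidene-4-[(2-methylprop-2-enoyl)oxy]-2-oxo-2,3,3a,4,5,8,9,11a-octahydrocyclodeca[b]furan-6-carboxylate | C=C(C)C(=O)O[C@H]1[C@H]2C(=C)C(=O)O[C@@H]2/C=C(/CO)CC/C=C(/C(=O)OC)[C@H]1OC(C)=O | target

Total step count: 15. Longest linear sequence: 13 steps (steps 1–4 and 7–15); steps 5 and 6 make the second fragment.

Steps most likely to fail

1. Step 11 (key annulation). The vinylpalladium species may be lost to protodebromination or to oligomerisation of 18 before it adds to the hindered ring diene. The carboxylate may also close on the palladium face and give the cis-fused lactone, and the facial selectivity at C7 may be low. Fallback, setting out from 17 and coming back at 19: a radical-polar annulation with Mn(OAc)3 (trivalent manganese, 2.2 equiv) and allyl hydrogen malonate in AcOH at 50 °C. The malonyl radical adds to C7, the allyl radical is oxidised to the cation and the free acid closes on C6, which should give 6-methyl 3-(prop-2-en-1-yl) (3aS,4R,5R,6E,10E,11aR)-10-{[tert-butyl(diphenyl)silyl]oxymethyl}-5-hydroxy-4-[(4-methoxybenzyl)oxy]-2-oxo-2,3,3a,4,5,8,9,11a-octahydrocyclodeca[b]furan-3,6-dicarboxylate F1 as a mixture at C11. Deallylation with Pd(PPh3)4 and morpholine in THF gives the lactone acid (3aS,4R,5R,6E,10E,11aR)-10-{[tert-butyl(diphenyl)silyl]oxymethyl}-5-hydroxy-6-(methoxycarbonyl)-4-[(4-methoxybenzyl)oxy]-2-oxo-2,3,3a,4,5,8,9,11a-octahydrocyclodeca[b]furan-3-carboxylic acid F2. Decarboxylative methylenation (aqueous formaldehyde, Et2NH, then AcOH/NaOAc, rt) installs C13 and returns 19.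

2. Step 10 (ring-closing metathesis). Intermolecular metathesis may outrun closure of the strained triene ring, and the catalyst may rest as an unreactive vinyl alkylidene or be held by the hydroxy ester. Fallback, setting out from 15 and coming back at 17: the order of ring closure and carbonylation is exchanged, so the ring is closed before the ester exists. The same ruthenium catalyst at 1 mM acts on iodide 15, which has no ester to bind the alkylidene, and should give (1S,2R,3Z,5E,9E)-6-{[tert-butyl(diphenyl)silyl]oxymethyl}-10-iodo-2-[(4-methoxybenzyl)oxy]cyclodeca-3,5,9-trien-1-ol F3. Methoxycarbonylation of F3 under the conditions of step 9 then gives 17.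

3. Step 14 (Mitsunobu inversion). Displacement at the hindered C8 may be slow enough for elimination to compete, and the neighbouring C9 acetate may take part through an acetoxonium ion, which would give retention or acyl scrambling. Fallback, setting out from 19 and coming back at 23: the inversion is run with a non-participating neighbour.
   - 19 is silylated at C9 (TESOTf, 2,6-lutidine, CH2Cl2, −78 °C) to methyl (3aS,4R,5R,6E,10E,11aR)-10-{[tert-butyl(diphenyl)silyl]oxymethyl}-4-[(4-methoxybenzyl)oxy]-3-methylidene-2-oxo-5-[(triethylsilyl)oxy]-2,3,3a,4,5,8,9,11a-octahydrocyclodeca[b]furan-6-carboxylate F4.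
   - DDQ (buffered CH2Cl2) gives the C8 alcohol methyl (3aR,4R,5R,6E,10E,11aR)-10-{[tert-butyl(diphenyl)silyl]oxymethyl}-4-hydroxy-3-methylidene-2-oxo-5-[(triethylsilyl)oxy]-2,3,3a,4,5,8,9,11a-octahydrocyclodeca[b]furan-6-carboxylate F5.
   - Mitsunobu esterification with 22 (PPh3, DIAD) gives the inverted ester methyl (3aS,4S,5R,6E,10E,11aR)-10-{[tert-butyl(diphenyl)silyl]oxymethyl}-3-methylidene-4-[(2-methylprop-2-enoyl)oxy]-2-oxo-5-[(triethylsilyl)oxy]-2,3,3a,4,5,8,9,11a-octahydrocyclodeca[b]furan-6-carboxylate F6.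
   - Selective removal of the triethylsilyl group (PPTS, MeOH, 0 °C) gives methyl (3aS,4S,5R,6E,10E,11aR)-10-{[tert-butyl(diphenyl)silyl]oxymethyl}-5-hydroxy-3-methylidene-4-[(2-methylprop-2-enoyl)oxy]-2-oxo-2,3,3a,4,5,8,9,11a-octahydrocyclodeca[b]furan-6-carboxylate F7.
   - Acetylation (Ac2O, pyridine) gives 23.

Further compounds

F1 | step 11 | 6-methyl 3-(prop-2-en-1-yl) (3aS,4R,5R,6E,10E,11aR)-10-{[tert-butyl(diphenyl)silyl]oxymethyl}-5-hydroxy-4-[(4-methoxybenzyl)oxy]-2-oxo-2,3,3a,4,5,8,9,11a-octahydrocyclodeca[b]furan-3,6-dicarboxylate (mixture at C3) | COc1ccc(CO[C@@H]2[C@H]3C(C(=O)OCC=C)C(=O)O[C@@H]3/C=C(/CO[Si](c4ccccc4)(c4ccccc4)C(C)(C)C)CC/C=C(/C(=O)OC)[C@H]2O)cc1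
F2 | step 11 | (3aS,4R,5R,6E,10E,11aR)-10-{[tert-butyl(diphenyl)silyl]oxymethyl}-5-hydroxy-6-(methoxycarbonyl)-4-[(4-methoxybenzyl)oxy]-2-oxo-2,3,3a,4,5,8,9,11a-octahydrocyclodeca[b]furan-3-carboxylic acid (mixture at C3) | COc1ccc(CO[C@@H]2[C@H]3C(C(=O)O)C(=O)O[C@@H]3/C=C(/CO[Si](c4ccccc4)(c4ccccc4)C(C)(C)C)CC/C=C(/C(=O)OC)[C@H]2O)cc1
F3 | step 10 | (1S,2R,3Z,5E,9E)-6-{[tert-butyl(diphenyl)silyl]oxymethyl}-10-iodo-2-[(4-methoxybenzyl)oxy]cyclodeca-3,5,9-trien-1-ol | I/C1=C/CC/C(CO[Si](c2ccccc2)(c2ccccc2)C(C)(C)C)=C\C=C/[C@@H](OCc2ccc(OC)cc2)[C@@H]1O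
F4 | step 14 | methyl (3aS,4R,5R,6E,10E,11aR)-10-{[tert-butyl(diphenyl)silyl]oxymethyl}-4-[(4-methoxybenzyl)oxy]-3-methylidene-2-oxo-5-[(triethylsilyl)oxy]-2,3,3a,4,5,8,9,11a-octahydrocyclodeca[b]furan-6-carboxylate | COc1ccc(CO[C@@H]2[C@H]3C(=C)C(=O)O[C@@H]3/C=C(/CO[Si](c4ccccc4)(c4ccccc4)C(C)(C)C)CC/C=C(/C(=O)OC)[C@H]2O[Si](CC)(CC)CC)cc1
F5 | step 14 | methyl (3aR,4R,5R,6E,10E,11aR)-10-{[tert-butyl(diphenyl)silyl]oxymethyl}-4-hydroxy-3-methylidene-2-oxo-5-[(triethylsilyl)oxy]-2,3,3a,4,5,8,9,11a-octahydrocyclodeca[b]furan-6-carboxylate | O[C@@H]1[C@H]2C(=C)C(=O)O[C@@H]2/C=C(/CO[Si](c3ccccc3)(c3ccccc3)C(C)(C)C)CC/C=C(/C(=O)OC)[C@H]1O[Si](CC)(CC)CC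
F6 | step 14 | methyl (3aS,4S,5R,6E,10E,11aR)-10-{[tert-butyl(diphenyl)silyl]oxymethyl}-3-methylidene-4-[(2-methylprop-2-enoyl)oxy]-2-oxo-5-[(triethylsilyl)oxy]-2,3,3a,4,5,8,9,11a-octahydrocyclodeca[b]furan-6-carboxylate | C=C(C)C(=O)O[C@H]1[C@H]2C(=C)C(=O)O[C@@H]2/C=C(/CO[Si](c3ccccc3)(c3ccccc3)C(C)(C)C)CC/C=C(/C(=O)OC)[C@H]1O[Si](CC)(CC)CC
F7 | step 14 | methyl (3aS,4S,5R,6E,10E,11aR)-10-{[tert-butyl(diphenyl)silyl]oxymethyl}-5-hydroxy-3-methylidene-4-[(2-methylprop-2-enoyl)oxy]-2-oxo-2,3,3a,4,5,8,9,11a-octahydrocyclodeca[b]furan-6-carboxylate | C=C(C)C(=O)O[C@H]1[C@H]2C(=C)C(=O)O[C@@H]2/C=C(/CO[Si](c3ccccc3)(c3ccccc3)C(C)(C)C)CC/C=C(/C(=O)OC)[C@H]1O
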